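The earlier runs and the new flask stem from a simulated flask on assumed constants; scatter was added.

Saturday's is read at 50 min, and the meeting agreed to reckon towards that time, for bis adduct in the cedar run read lower at 40.0 min than at 10.0 min.

| setting | cedar | Wednesday's | Saturday's |
|---|---|---|---|
| substrate | 1 M | 1.0 M | 1.0 M |
| reagent | 1.1 equiv | 3.00 equiv | 0.800 equiv |
| capture agent | 0.30 M | 0.300 M | 0.300 M |
| remark | run made earlier |  |  |
| time |  | 50 min | 50 min |

- cedar (time / min: bis adduct / %, tris adduct / %): 5.00: 6.1, 0; 10.0: 9.5, 0.3; 15.0: 9.4, 1.3; 20.0: 9.2, 0.1; 25.0: 8.6, 0.2; 30.0: 7.3, 0.4; 40.0: 6.1, 0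

(each reading ± 0.3 percentage points)

1. which of these holds the largest part of the substrate at the end of Wednesday's (mono adduct / tris adduct / substrate / bis adduct / tetra adduct)
2. which of these holds the largest part of the substrate at the end of Saturday's (mono adduct / tris adduct / substrate / bis adduct / tetra adduct)
3. final bis adduct in Saturday's, as a percentage of the substrate charged



The analyst pointed out that bis adduct in the cedar run read 9.5% after 10.0 min, held for a while, then sagged, with the highest tris adduct reading at 1.3%. She proposed reading the last stretch by itself, on the assumption that fresh making had faded there. A first-order fall integrates to c(bis adduct, t) = c(bis adduct, peak) · exp(−λ(t − t peak)), and the readings at 25.0 min and 40.0 min give the tail constant λ, the net apparent first-order fall of bis adduct once making has faded, 0.0229 min⁻¹. That is a half-life of 30.3 min, as read.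

The process chemist objected that Saturday's has less reagent, the limiting reagent there at 0.800 equiv. The analyst answered by scaling the peak with the charge, from 1.1 equiv to 0.800 equiv, which gives 6.91%, and by starting the fall at 10.0 min. Her own figure for Saturday's was 2.76%.

The forecast, tabled by a colleague, named tris adduct for Wednesday's and mono adduct for Saturday's, and put bis adduct in Saturday's at 0.3%, lower than her figure, holding that “the capture agent is draining it”.

    substrate + reagent → mono adduct (k = 0.00197 L mol⁻¹ s⁻¹)
    reagent + mono adduct → bis adduct (k = 0.00190 L mol⁻¹ s⁻¹)
    reagent + tris adduct → tetra adduct (k = 0.0114 L mol⁻¹ s⁻¹)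
    tris adduct → over-reaction product B (k = 0.00380 s⁻¹)
    reagent + bis adduct → tris adduct (k = 0.00128 L mol⁻¹ s⁻¹)
    bis adduct + capture agent → trapped intermediate (k = 0.00669 L mol⁻¹ s⁻¹)
    tris adduct → over-reaction product A (k = 1.13 × 10⁻⁵ s⁻¹)

Saturday's ends at 1.75% bis adduct, against 2.76% from the scaled peak and the tail constant. Of the species asked, substrate holds the most in Saturday's at 43.1%, and tetra adduct the most in Wednesday's at 35.1%. At 50.0 min in Saturday's, bis adduct is made more slowly than it is used up, each step taken net, at a ratio of 0.206. For Saturday's read early, at 12 min, the scaled peak and λ give 6.60%, and the flask stands at 6.12%.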